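- Watch the pool. In both earlier runs the solid substrate disappears ahead of the target, so something dissolved and unreacted stands between them. You can treat it as a reservoir with a steady feed and a pseudo-first-order drain.

| setting | north-west | east | flask |
|---|---|---|---|
| solid substrate | 0.12 M | 0.12 M | 0.12 M |
| acid | 0.18 mM | 0.72 mM | 0.360 mM |
| remark | run made earlier | run made earlier |  |
| time |  |  | 50 min |

| run | time / min | solid substrate / % | target / % |
|---|---|---|---|
| north-west | 5.00 | 99.7 | 0 |
| north-west | 12.0 | 98.9 | 0 |
| north-west | 25.0 | 96.8 | 0.6 |
| north-west | 60.0 | 93.2 | 3.8 |
| east | 15.0 | 97.9 | 1.2 |
| east | 30.0 | 96.4 | 2.7 |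
| east | 50.0 | 93.6 | 5.1 |
| east | 60.0 | 92.4 | 6.4 |

(readings scatter by 0.3 percentage points)

* part of the solid substrate that has reacted (what has only dissolved counts as not reacted) at 50 min
* pH of the solution at 50 min

- acid is the free proton; pH is minus the decimal logarithm of its molar concentration
- given per volume of solution although it is solid: solid substrate
- at the start none of the solid substrate is in solution
- what has only dissolved of solid substrate counts as not reacted

- Averaged over the two runs, the feed is a fraction 0.00120 min⁻¹ of the charge.
- In the east run the pool stands near 1.20%, so its drain roughly matches its feed, and pool over feed gives 9.47 min.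
- In the north-west run the pool averages 2.80% between its last two readings. The target's gain over that stretch gives 30.6 min, longer at the lower acid. Both are rough readings, given the scatter.
- Drawing the drain rate as a straight line in acid, I get for this flask the lifetime of the pool, the mean wait of dissolved material before it reacts: 17.6 min.
- The target's rate starts at zero and climbs toward the feed, its shortfall shrinking by a factor e each lifetime. By 50 min you have counted 2.84 lifetimes, so the shortfall is 0.0584 of the feed. The summed shortfall costs 16.6 min of feeding, and my reckoning for the reacted part is 4.02%.
- The east run made 7.68 mM of target with 0.72 mM of acid present, so I keep the acid unspent and the pH as charged.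
- The forecast gave 4% and pH 3.44, holding that “the acid is catalytic”.
- The flask gives 4.16% and pH 3.44, with the acid at 100% of its charge.

    weak acid ⇌ conjugate base + acid, settled at all times (K = 7.90 × 10⁻⁹ M)
    solid substrate ⇌ starting material, rate k2*(cs2 - [starting material]) while solid is left; crystals form when [starting material] > cs2 (solubility = 19.0 mM, k = 0.00862 min⁻¹)
    starting material → weak acid + target (k = 0.0176 min⁻¹)
    starting material + acid → weak acid + acid + target (k = 107 M⁻¹ min⁻¹)

- The pool is the starting material. Its low solubility, which also sets how fast it dissolves, is the main reason for so small a reacted part: the same flask run without that limit reaches 93.6%. Feed times the filled part of 17.6 min gives a pool of 1.99%, and the flask holds 2.03%.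
- Left until 2.0 h, the neighbour flask has counted 6.82 lifetimes, so it has paid the full lag of one lifetime, and feed times the remaining time gives 12.3%. The computed neighbour shows 12.4%.

The earlier runs and the new flask stem from a simulated flask for substances that don't exist; noise was put on by code.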